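All runs were generated by integration for substances that don't exist; the scatter is artificial.

74 % of the charge stands as intermediate A at 0.333 h, and you have to judge whether that reading is already the top of the peak in this flask.

in all of them: substrate 1.5 M

| flask | remark | time |
|---|---|---|
| oak | the very flask that is asked about, followed so far |  |
| flask |  | 10 h |

oak run (percent of the substrate charged)

| time / h | intermediate A / % | target / % |
|---|---|---|
| 0.100 | 48 | 1 |
| 0.333 | 74 | 0 |
| 1.00 | 58 | 4 |
| 3.00 | 24 | 17 |

(scatter of a reading: 1.5 percentage points)

1. when, up to 10 h, the flask holds most intermediate A
2. the amount of intermediate A, in percent of the substrate charged, at that time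

- the analysis behind the earlier runs scatters by 1.5 percentage points, standard deviation

The crude answer is that reading itself. But the readings lie far apart, and the top could hide anywhere before 1.00 h. So take as the zero of the scale the clean case, in which all the substrate becomes intermediate A. Between 1.00 h and 3.00 h intermediate A falls at 0.441 h⁻¹, which puts the tail, traced back to time zero, at 90.2 %.

With that start, the first reading gives a rise of 8.57 h⁻¹, and the curve tops at 0.365 h with 72.8 %. You may object that this lies under the measured 74 %, but the gap of 1.2 percentage points stands against a scatter of 1.5 points.

A second objection: the clean case does not trace back to the whole charge. With these two rates its tail starts at the rise over the rise minus the fall, 105 %. Against that zero, 14.5 % is lacking; call this share of the charge, by which the traced-back tail falls short of the clean one, the early loss, a loss of selectivity. It rests on readings with scatter, so it is a coarse reading.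

The forecast, slightly apart from my reckoning, says 0.37 h and 74 %, adding: “A later rise is implausible unless A re-forms”.

    intermediate B → target (k = 0.00290 min⁻¹)
    intermediate A → intermediate B (k = 0.00830 min⁻¹)
    substrate + intermediate A → side product (k = 0.0100 L mol⁻¹ min⁻¹)
    substrate → intermediate A (k = 0.120 min⁻¹)

The flask peaks at 0.372 h with 74.6 % of intermediate A, as forecast. Side product, each counting as two, ends this flask at 10.2 %, against the early loss of 14.5 %, and already stands at 9.25 % at 0.372 h. Now scale the early loss with the charge for a neighbour flask charged with 2.5 M of substrate, time and all else held: it gives 24.1 %. That neighbour ends with 15.7 % of side product, more than this flask but less than the scaled figure, and its intermediate A peaks at 70.4 %, lower than the 74.6 % here.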